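**Plan**

1. Retrosynthesis: the C4–C5 epoxide goes back to the 4Z-olefin, and the C14 aldehyde and C9 acetate to a silylene-protected 9,14-diol. The lactone bond O6–C12 and the bond C5–C6 are then cut together, which opens both rings to an acyclic Z-alkenyl iodide/aldehyde. Last, C7–C8 (Barbier allylation) and C1=C10 (Wittig) are cut.
2. Enabling feature: the epoxide carbon C5 is bonded to the lactone carbinol C6, so C4=C5–C6(O) is an allylic alkoxide whose oxygen is γ to the C12 ester on C11. An alkenylmetal at C5 adding to a C6 aldehyde therefore closes the ten-membered carbocycle (C1–C10) and, through the alkoxide, the γ-lactone (O6–C6–C7–C11–C12) in one operation.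
3. Forward order: the C1–C5 iodide and the C8–C10 glycerate unit are joined by Wittig (C1=C10) and C14 is oxygenated. The C6/C7/C11–C13 acrylate unit is added by allylation (C7–C8). The carbocycle and then the lactone form in the key step, and the epoxide ring is made last.
4. Stereochemistry: C9 comes from methyl (S)-glycerate acetonide. C8 (Felkin–Anh) and C7 (chair transition state) are set in the allylation, and C6 in the key step under control of C7. C4/C5 are set by bromohydrin formation and inverting closure, on the face of the 4Z-olefin opposite to electrophilic attack. Z-C4=C5 comes from chelation-controlled carboalumination; the C1=C10 geometry from the α-alkoxy-ketone Wittig and the SeO2 [2,3]-shift.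

Key step: step 16

Remark: germacrane numbering of the target is used throughout (ring C1–C10; C11–C13 the 2-propenoate arm on C7 with C12 the carbonyl; C14 on C10; C15 the methyl on C4). The given SMILES is read as a cis 4,5-epoxide (C3 and C6 on the same side) and a 1(10)-olefin with C2 and C9 cis. Compounds 1, 6, 15 and 16 are assumed to be purchased (16 as its aqueous solution).

**Route**

Step 1
Reactants: 1 pent-4-yn-1-ol
Product: 3 (Z)-5-iodo-4-methylpent-4-en-1-ol, via cyclic alkenylalane 2 (not isolated)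
Conditions: Me3Al (3 equiv), Cp2ZrCl2 (0.25 equiv), ClCH2CH2Cl, rt then reflux; I2, THF, −30 → 0 °C
Reagents that add atoms: trimethylaluminium C[Al](C)C; iodine I-I
Why: Zirconium-catalysed methylalumination followed by thermal, alkoxide-chelation-driven isomerization of the alkenylalane (Negishi anti-carbometalation of ω-alkynols) should place methyl and aluminium anti, so that iodinolysis with retention gives the Z-iodoalkene that becomes C4=C5.

Step 2
Reactants: 3 (Z)-5-iodo-4-methylpent-4-en-1-ol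
Product: 4 (Z)-1,5-diiodo-2-methylpent-1-ene
Conditions: I2, PPh3, imidazole, CH2Cl2, 0 °C → rt
Reagents that add atoms: iodine I-I
Why: Appel-type iodination converts the primary alcohol into the iodide by SN2 displacement of the oxyphosphonium group and leaves the alkenyl iodide untouched.

Step 3
Reactants: 4 (Z)-1,5-diiodo-2-methylpent-1-ene
Product: 5 [(Z)-5-iodo-4-methylpent-4-en-1-yl]triphenylphosphonium iodide
Conditions: PPh3, MeCN, reflux
Reagents that add atoms: triphenylphosphine c1ccc(cc1)P(c1ccccc1)c1ccccc1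
Why: SN2 quaternization of the phosphine occurs only at the primary alkyl iodide, because the sp2 carbon–iodine bond is inert without a metal catalyst.

Step 4
Reactants: 6 methyl (S)-2,2-dimethyl-1,3-dioxolane-4-carboxylate
Product: 7 (S)-N-methoxy-N,2,2-trimethyl-1,3-dioxolane-4-carboxamide
Conditions: MeNH(OMe)·HCl, i-PrMgCl, THF, −20 °C
Reagents that add atoms: N,O-dimethylhydroxylamine hydrochloride CNOC.Cl
Why: Aminolysis of the ester by the chloromagnesium amide (Weinreb amide formation) at low temperature should leave the α-stereocenter, the future C9, untouched.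

Step 5
Reactants: 7 (S)-N-methoxy-N,2,2-trimethyl-1,3-dioxolane-4-carboxamide
Product: 8 (S)-1-(2,2-dimethyl-1,3-dioxolan-4-yl)ethan-1-one
Conditions: MeMgBr, THF, −78 → 0 °C
Reagents that add atoms: methylmagnesium bromide C[Mg]Br
Why: The stable magnesium chelate of the Weinreb amide stops the Grignard addition at the methyl ketone stage (Weinreb ketone synthesis).

Step 6
Reactants: 5 [(Z)-5-iodo-4-methylpent-4-en-1-yl]triphenylphosphonium iodide; 8 (S)-1-(2,2-dimethyl-1,3-dioxolan-4-yl)ethan-1-one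
Product: 10 (4R)-4-[(2Z,6Z)-7-iodo-6-methylhepta-2,6-dien-2-yl]-2,2-dimethyl-1,3-dioxolane, via phosphorus ylide 9 (not isolated)
Conditions: NaN(SiMe3)2, THF, −78 °C; then 8, −78 °C → rt
Reagents that add atoms: none
Why: Wittig olefination of an α-alkoxy ketone with a non-stabilized ylide should give the Z-trisubstituted olefin in which the ylide chain (C2) is cis to the oxygenated carbon C9, and the silylamide base spares the alkenyl iodide.

Step 7
Reactants: 10 (4R)-4-[(2Z,6Z)-7-iodo-6-methylhepta-2,6-dien-2-yl]-2,2-dimethyl-1,3-dioxolane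
Product: 11 (2Z,6Z)-2-[(4R)-2,2-dimethyl-1,3-dioxolan-4-yl]-7-iodo-6-methylhepta-2,6-dien-1-ol
Conditions: SeO2 (cat.), t-BuOOH, CH2Cl2, 0 °C → rt
Reagents that add atoms: tert-butyl hydroperoxide CC(C)(C)OO; selenium dioxide O=[Se]=O
Why: The SeO2 ene reaction/[2,3]-sigmatropic shift (allylic oxidation) hydroxylates the methyl group on the more substituted carbon of the electron-rich olefin and delivers the hydroxymethyl group (C14) trans to C2, which also corrects any minor geometric isomer from step 6, while the iodo-olefin is deactivated.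

Step 8
Reactants: 11 (2Z,6Z)-2-[(4R)-2,2-dimethyl-1,3-dioxolan-4-yl]-7-iodo-6-methylhepta-2,6-dien-1-ol
Product: 12 (2R,3Z,7Z)-3-(hydroxymethyl)-8-iodo-7-methylocta-3,7-diene-1,2-diol
Conditions: AcOH/H2O (4:1), 40 °C
Reagents that add atoms: none
Why: Acid-catalysed acetal hydrolysis frees the C8/C9 diol, and the allylic alcohol and the alkenyl iodide tolerate aqueous acetic acid.

Step 9
Reactants: 12 (2R,3Z,7Z)-3-(hydroxymethyl)-8-iodo-7-methylocta-3,7-diene-1,2-diol
Product: 13 [(4R,5Z)-2,2-di-tert-butyl-5-[(Z)-5-iodo-4-methylpent-4-en-1-ylidene]-1,3,2-dioxasilinan-4-yl]methanol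
Conditions: t-Bu2Si(OTf)2, 2,6-lutidine, CH2Cl2, −40 → 0 °C
Reagents that add atoms: di-tert-butylsilyl bis(trifluoromethanesulfonate) CC(C)(C)[Si](OS(=O)(=O)C(F)(F)F)(OS(=O)(=O)C(F)(F)F)C(C)(C)C
Why: The di-tert-butylsilylene group closes preferentially to the six-membered 1,3-dioxasilinane over O9 and O14 (as on nucleoside 3',5'-diols), which leaves the primary C8 hydroxyl free.

Step 10
Reactants: 13 [(4R,5Z)-2,2-di-tert-butyl-5-[(Z)-5-iodo-4-methylpent-4-en-1-ylidene]-1,3,2-dioxasilinan-4-yl]methanol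
Product: 14 (4R,5Z)-2,2-di-tert-butyl-5-[(Z)-5-iodo-4-methylpent-4-en-1-ylidene]-1,3,2-dioxasilinane-4-carbaldehyde
Conditions: Dess–Martin periodinane, CH2Cl2, 0 °C → rt
Reagents that add atoms: none
Why: Dess–Martin oxidation gives the α-silyloxy aldehyde under non-basic conditions that should not epimerize C9.

Step 11
Reactants: 15 methyl acrylate; 16 2,2-dimethoxyacetaldehyde
Product: 17 methyl 3-hydroxy-4,4-dimethoxy-2-methylidenebutanoate (racemic)
Conditions: DABCO (0.5 equiv), 1,4-dioxane/H2O, rt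
Reagents that add atoms: none
Why: Morita–Baylis–Hillman reaction of the activated α,α-dialkoxy aldehyde with methyl acrylate; the racemic carbinol center is destroyed in the next step.

Step 12
Reactants: 17 methyl 3-hydroxy-4,4-dimethoxy-2-methylidenebutanoate
Product: 18 methyl (Z)-2-(bromomethyl)-4,4-dimethoxybut-2-enoate
Conditions: NBS, Me2S, CH2Cl2, 0 °C → rt
Reagents that add atoms: N-bromosuccinimide O=C1CCC(=O)N1Br
Why: Corey–Kim-type activation of the alcohol and SN2' attack of bromide give the rearranged primary allylic bromide with the acetal-bearing carbon cis to CH2Br, as is general for Baylis–Hillman adducts.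

Step 13
Reactants: 14 (4R,5Z)-2,2-di-tert-butyl-5-[(Z)-5-iodo-4-methylpent-4-en-1-ylidene]-1,3,2-dioxasilinane-4-carbaldehyde; 18 methyl (Z)-2-(bromomethyl)-4,4-dimethoxybut-2-enoate
Product: 19 methyl (3R,4S)-4-[(4R,5Z)-2,2-di-tert-butyl-5-[(Z)-5-iodo-4-methylpent-4-en-1-ylidene]-1,3,2-dioxasilinan-4-yl]-3-(dimethoxymethyl)-4-hydroxy-2-methylidenebutanoate
Conditions: indium powder, THF/H2O (1:1), rt
Reagents that add atoms: none
Why: The indium Barbier allylation proceeds by γ-attack through a chair six-membered transition state, which should give the 7,8-syn adduct, while Felkin–Anh attack anti to the C9–O bond of the α-silyloxy aldehyde should give the 8,9-anti relationship; in water the hydroxy ester is isolated without lactonization.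

Step 14
Reactants: 19 methyl (3R,4S)-4-[(4R,5Z)-2,2-di-tert-butyl-5-[(Z)-5-iodo-4-methylpent-4-en-1-ylidene]-1,3,2-dioxasilinan-4-yl]-3-(dimethoxymethyl)-4-hydroxy-2-methylidenebutanoate
Product: 20 methyl (3R,4S)-4-[(4R,5Z)-2,2-di-tert-butyl-5-[(Z)-5-iodo-4-methylpent-4-en-1-ylidene]-1,3,2-dioxasilinan-4-yl]-3-(dimethoxymethyl)-4-[(2-methylprop-2-enoyl)oxy]-2-methylidenebutanoate
Conditions: methacrylic anhydride, Et3N, DMAP (cat.), CH2Cl2, 0 °C → rt
Reagents that add atoms: methacrylic anhydride C=C(C)C(=O)OC(=O)C(C)=C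
Why: DMAP-catalysed acylation installs the C8 methacrylate before the hydroxy ester can lactonize toward O8.

Step 15
Reactants: 20 methyl (3R,4S)-4-[(4R,5Z)-2,2-di-tert-butyl-5-[(Z)-5-iodo-4-methylpent-4-en-1-ylidene]-1,3,2-dioxasilinan-4-yl]-3-(dimethoxymethyl)-4-[(2-methylprop-2-enoyl)oxy]-2-methylidenebutanoate
Product: 21 methyl (3R,4S)-4-[(4R,5Z)-2,2-di-tert-butyl-5-[(Z)-5-iodo-4-methylpent-4-en-1-ylidene]-1,3,2-dioxasilinan-4-yl]-3-formyl-4-[(2-methylprop-2-enoyl)oxy]-2-methylidenebutanoate
Conditions: LiBF4, MeCN/H2O (98:2), rt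
Reagents that add atoms: water O
Why: LiBF4 in wet acetonitrile hydrolyses the dimethyl acetal under nearly neutral conditions, avoiding base that would epimerize C7 or eliminate the β-acyloxy group; the aldehyde is used at once.

Step 16
Reactants: 21 methyl (3R,4S)-4-[(4R,5Z)-2,2-di-tert-butyl-5-[(Z)-5-iodo-4-methylpent-4-en-1-ylidene]-1,3,2-dioxasilinan-4-yl]-3-formyl-4-[(2-methylprop-2-enoyl)oxy]-2-methylidenebutanoate
Product: 23 (1(10)Z,4Z,6R,7S,8S,9R)-9,14-O-(di-tert-butylsilanediyl)-9,14-dihydroxy-8-(methacryloyloxy)germacra-1(10),4,11(13)-trien-12,6-olide, via chromium alkoxide 22 (not isolated)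
Conditions: CrCl2 (10 equiv), NiCl2 (0.1 equiv), DMSO, rt, 0.002 M (slow addition)
Reagents that add atoms: none
Why: Zerovalent nickel inserts into the alkenyl carbon–iodine bond at C5, transmetalation to trivalent chromium gives an alkenylchromium reagent that adds to the C6 aldehyde (Nozaki–Hiyama–Kishi reaction; the closest known type is the NHK macrocyclization to medium-ring allylic alcohols), and the chromium alkoxide 22 then acylates itself on the neighbouring C12 methyl ester, as chromium alkoxides do in 2-(bromomethyl)acrylate additions that give α-methylene-γ-butyrolactones directly. The ten-membered carbocycle closes in a 10-exo-trig mode (C5 onto C6=O) and the lactone in a 5-exo-trig mode (O6 onto C12=O with loss of methoxide). The new stereocenter C6 is controlled by C7: in the Felkin–Anh arrangement the tether carbon C8 lies anti to the incoming C5 and the 2-propenoate arm gauche to the carbonyl oxygen, which should place O6 syn to C11 and lead to the trans-fused lactone. C4=C5 keeps its Z geometry because trisubstituted alkenylchromium reagents couple with retention. The step needs aldehyde-over-ester chemoselectivity (organochromium reagents do not add to esters or acrylates), cyclization over oligomerization (high dilution; the two Z-olefins and the dioxasilinane ring pre-fold the chain) and survival of the base-sensitive β-acyloxy aldehyde (the medium is non-basic).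

Step 17
Reactants: 23 (1(10)Z,4Z,6R,7S,8S,9R)-9,14-O-(di-tert-butylsilanediyl)-9,14-dihydroxy-8-(methacryloyloxy)germacra-1(10),4,11(13)-trien-12,6-olide
Product: 24 (1(10)Z,4Z,6R,7S,8S,9R)-9,14-dihydroxy-8-(methacryloyloxy)germacra-1(10),4,11(13)-trien-12,6-olide
Conditions: HF·pyridine, pyridine/THF, 0 °C
Reagents that add atoms: none
Why: Fluoride cleavage of the silylene frees the 9,14-diol without touching the esters or the α-methylene lactone.

Step 18
Reactants: 24 (1(10)Z,4Z,6R,7S,8S,9R)-9,14-dihydroxy-8-(methacryloyloxy)germacra-1(10),4,11(13)-trien-12,6-olide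
Product: 25 (1(10)E,4Z,6R,7S,8S,9R)-9-hydroxy-8-(methacryloyloxy)-14-oxogermacra-1(10),4,11(13)-trien-12,6-olide
Conditions: PhI(OAc)2, TEMPO (cat.), CH2Cl2, rt
Reagents that add atoms: none
Why: The TEMPO/PhI(OAc)2 oxidation is selective for the primary allylic alcohol over the secondary C9 alcohol and stops at the aldehyde, so the enal with C14 trans to C2 results.

Step 19
Reactants: 25 (1(10)E,4Z,6R,7S,8S,9R)-9-hydroxy-8-(methacryloyloxy)-14-oxogermacra-1(10),4,11(13)-trien-12,6-olide
Product: 26 (1(10)E,4Z,6R,7S,8S,9R)-9-acetoxy-8-(methacryloyloxy)-14-oxogermacra-1(10),4,11(13)-trien-12,6-olide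
Conditions: Ac2O, pyridine, CH2Cl2, 0 °C → rt
Reagents that add atoms: acetic anhydride CC(=O)OC(C)=O
Why: Acetylation of the secondary allylic alcohol is run without DMAP, to avoid SN2' displacement of the resulting Baylis–Hillman-type acetate.

Step 20
Reactants: 26 (1(10)E,4Z,6R,7S,8S,9R)-9-acetoxy-8-(methacryloyloxy)-14-oxogermacra-1(10),4,11(13)-trien-12,6-olide
Product: 27 (1(10)E,4R,5R,6S,7R,8S,9R)-9-acetoxy-5-bromo-4-hydroxy-8-(methacryloyloxy)-14-oxogermacra-1(10),11(13)-dien-12,6-olide
Conditions: NBS, THF/H2O (4:1), 0 °C, dark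
Reagents that add atoms: N-bromosuccinimide O=C1CCC(=O)N1Br; water O
Why: Bromonium formation should occur only at the electron-richest olefin C4=C5 (the enal, the α-methylene lactone and the methacrylate are deactivated) and on the exposed face trans to O6 (the face peracids attack in medium-ring allylic esters), and water opens it anti to give the bromohydrin.

Step 21
Reactants: 27 (1(10)E,4R,5R,6S,7R,8S,9R)-9-acetoxy-5-bromo-4-hydroxy-8-(methacryloyloxy)-14-oxogermacra-1(10),11(13)-dien-12,6-olide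
Product: 28 CNP0121379.1 (target): (1(10)E,4R,5S,6S,7R,8S,9R)-9-acetoxy-4,5-epoxy-8-(methacryloyloxy)-14-oxogermacra-1(10),11(13)-dien-12,6-olide
Conditions: K2CO3, MeCN, 0 °C → rt
Reagents that add atoms: none
Why: Intramolecular SN2 displacement of bromide by the vicinal alkoxide (3-exo-tet) inverts C5 and places the epoxide oxygen on the face opposite to the one attacked by bromine, that is cis to O6 as in the target, with the cis (C3/C6) geometry of the olefin preserved.

**Compound list**

1 | pent-4-yn-1-ol | C#CCCCO | starting material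
2 | 2,4-dimethyl-2,5,6,7-tetrahydro-1,2-oxaluminepine (cyclic Z-alkenylalane alkoxide) | C[Al]1OCCC/C(C)=C\1 | intermediate (not isolated)
3 | (Z)-5-iodo-4-methylpent-4-en-1-ol | I/C=C(C)\CCCO | intermediate
4 | (Z)-1,5-diiodo-2-methylpent-1-ene | I/C=C(C)\CCCI | intermediate
5 | [(Z)-5-iodo-4-methylpent-4-en-1-yl]triphenylphosphonium iodide | I/C=C(C)\CCC[P+](c1ccccc1)(c1ccccc1)c1ccccc1.[I-] | intermediate
6 | methyl (S)-2,2-dimethyl-1,3-dioxolane-4-carboxylate | COC(=O)[C@@H]1COC(C)(C)O1 | starting material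
7 | (S)-N-methoxy-N,2,2-trimethyl-1,3-dioxolane-4-carboxamide | CON(C)C(=O)[C@@H]1COC(C)(C)O1 | intermediate
8 | (S)-1-(2,2-dimethyl-1,3-dioxolan-4-yl)ethan-1-one | CC(=O)[C@@H]1COC(C)(C)O1 | intermediate
9 | [(Z)-5-iodo-4-methylpent-4-en-1-ylidene]triphenylphosphorane | I/C=C(C)\CCC=P(c1ccccc1)(c1ccccc1)c1ccccc1 | intermediate (not isolated)
10 | (4R)-4-[(2Z,6Z)-7-iodo-6-methylhepta-2,6-dien-2-yl]-2,2-dimethyl-1,3-dioxolane | I/C=C(C)\CC/C=C(C)\[C@@H]1COC(C)(C)O1 | intermediate
11 | (2Z,6Z)-2-[(4R)-2,2-dimethyl-1,3-dioxolan-4-yl]-7-iodo-6-methylhepta-2,6-dien-1-ol | I/C=C(C)\CC/C=C(CO)\[C@@H]1COC(C)(C)O1 | intermediate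
12 | (2R,3Z,7Z)-3-(hydroxymethyl)-8-iodo-7-methylocta-3,7-diene-1,2-diol | I/C=C(C)\CC/C=C(CO)\[C@@H](O)CO | intermediate
13 | [(4R,5Z)-2,2-di-tert-butyl-5-[(Z)-5-iodo-4-methylpent-4-en-1-ylidene]-1,3,2-dioxasilinan-4-yl]methanol | I/C=C(C)\CC/C=C1\[C@H](CO)O[Si](C(C)(C)C)(C(C)(C)C)OC1 | intermediate
14 | (4R,5Z)-2,2-di-tert-butyl-5-[(Z)-5-iodo-4-methylpent-4-en-1-ylidene]-1,3,2-dioxasilinane-4-carbaldehyde | I/C=C(C)\CC/C=C1\[C@H](C=O)O[Si](C(C)(C)C)(C(C)(C)C)OC1 | intermediate
15 | methyl acrylate | C=CC(=O)OC | starting material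
16 | 2,2-dimethoxyacetaldehyde | COC(OC)C=O | starting material
17 | methyl 3-hydroxy-4,4-dimethoxy-2-methylidenebutanoate (racemic) | C=C(C(=O)OC)C(O)C(OC)OC | intermediate
18 | methyl (Z)-2-(bromomethyl)-4,4-dimethoxybut-2-enoate | COC(=O)/C(CBr)=C/C(OC)OC | intermediate
19 | methyl (3R,4S)-4-[(4R,5Z)-2,2-di-tert-butyl-5-[(Z)-5-iodo-4-methylpent-4-en-1-ylidene]-1,3,2-dioxasilinan-4-yl]-3-(dimethoxymethyl)-4-hydroxy-2-methylidenebutanoate | I/C=C(C)\CC/C=C1\[C@H]([C@@H](O)[C@@H](C(=C)C(=O)OC)C(OC)OC)O[Si](C(C)(C)C)(C(C)(C)C)OC1 | intermediate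
20 | methyl (3R,4S)-4-[(4R,5Z)-2,2-di-tert-butyl-5-[(Z)-5-iodo-4-methylpent-4-en-1-ylidene]-1,3,2-dioxasilinan-4-yl]-3-(dimethoxymethyl)-4-[(2-methylprop-2-enoyl)oxy]-2-methylidenebutanoate | I/C=C(C)\CC/C=C1\[C@H]([C@@H](OC(=O)C(C)=C)[C@@H](C(=C)C(=O)OC)C(OC)OC)O[Si](C(C)(C)C)(C(C)(C)C)OC1 | intermediate
21 | methyl (3R,4S)-4-[(4R,5Z)-2,2-di-tert-butyl-5-[(Z)-5-iodo-4-methylpent-4-en-1-ylidene]-1,3,2-dioxasilinan-4-yl]-3-formyl-4-[(2-methylprop-2-enoyl)oxy]-2-methylidenebutanoate | I/C=C(C)\CC/C=C1\[C@H]([C@@H](OC(=O)C(C)=C)[C@@H](C(=C)C(=O)OC)C=O)O[Si](C(C)(C)C)(C(C)(C)C)OC1 | intermediate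
22 | C6 dichlorochromium alkoxide of the ring-closed methyl ester (ten-membered carbocycle, C6–C9 as in 23, lactone not yet closed) | C=C(C)C(=O)O[C@H]1[C@@H](C(=C)C(=O)OC)[C@H](O[Cr](Cl)Cl)/C=C(C)\CC/C=C2/CO[Si](C(C)(C)C)(C(C)(C)C)O[C@@H]12 | intermediate (not isolated)
23 | (1(10)Z,4Z,6R,7S,8S,9R)-9,14-O-(di-tert-butylsilanediyl)-9,14-dihydroxy-8-(methacryloyloxy)germacra-1(10),4,11(13)-trien-12,6-olide | C=C(C)C(=O)O[C@H]1[C@H]2C(=C)C(=O)O[C@@H]2/C=C(C)\CC/C=C2/CO[Si](C(C)(C)C)(C(C)(C)C)O[C@@H]12 | intermediate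
24 | (1(10)Z,4Z,6R,7S,8S,9R)-9,14-dihydroxy-8-(methacryloyloxy)germacra-1(10),4,11(13)-trien-12,6-olide | C=C(C)C(=O)O[C@H]1[C@H]2C(=C)C(=O)O[C@@H]2/C=C(C)\CC/C=C(/CO)[C@H]1O | intermediate
25 | (1(10)E,4Z,6R,7S,8S,9R)-9-hydroxy-8-(methacryloyloxy)-14-oxogermacra-1(10),4,11(13)-trien-12,6-olide | C=C(C)C(=O)O[C@H]1[C@H]2C(=C)C(=O)O[C@@H]2/C=C(C)\CC/C=C(/C=O)[C@H]1O | intermediate
26 | (1(10)E,4Z,6R,7S,8S,9R)-9-acetoxy-8-(methacryloyloxy)-14-oxogermacra-1(10),4,11(13)-trien-12,6-olide | C=C(C)C(=O)O[C@H]1[C@H]2C(=C)C(=O)O[C@@H]2/C=C(C)\CC/C=C(/C=O)[C@H]1OC(C)=O | intermediate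
27 | (1(10)E,4R,5R,6S,7R,8S,9R)-9-acetoxy-5-bromo-4-hydroxy-8-(methacryloyloxy)-14-oxogermacra-1(10),11(13)-dien-12,6-olide | C=C(C)C(=O)O[C@H]1[C@H]2C(=C)C(=O)O[C@@H]2[C@@H](Br)[C@@](O)(C)CC/C=C(/C=O)[C@H]1OC(C)=O | intermediate
28 | CNP0121379.1: (1(10)E,4R,5S,6S,7R,8S,9R)-9-acetoxy-4,5-epoxy-8-(methacryloyloxy)-14-oxogermacra-1(10),11(13)-dien-12,6-olide | C=C(C)C(=O)O[C@H]1[C@H]2C(=C)C(=O)O[C@@H]2[C@@H]2O[C@]2(C)CC/C=C(/C=O)[C@H]1OC(C)=O | target

**Step count**

Total steps: 21. Longest linear sequence: 17 steps (steps 1–3, 6–10, 13–21).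

**Steps most likely to fail**

Step 16. The alkenylchromium may attack the wrong face of the C6 aldehyde, in which case the epimeric alkoxide would lactonize irreversibly to the cis-fused lactone; the aldehyde may also undergo β-elimination or oligomerization before ring closure. The fallback sets out from 21 and comes back at 23. The ring is closed under the chromium-catalytic NHK variant (CrCl2 cat., NiCl2 cat., Mn powder, Me3SiCl, THF), in which the cyclized alkoxide is silylated before it can lactonize, to give the C6-epimeric trimethylsilyl ethers F1. Citric acid in methanol frees the C6-epimeric allylic alcohols F2, and Dess–Martin oxidation gives the ten-membered dienone F3. A reagent-controlled Corey–Bakshi–Shibata reduction ((R)-2-methyl-CBS-oxazaborolidine, catecholborane, −78 °C, the alkenyl group acting as the large substituent) sets C6 and gives the single (6R)-alcohol F4, which lactonizes with PPTS (CH2Cl2, rt) to 23.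

Step 20. The bromonium ion may form on the other face of C4=C5, which would end as the 4,5-epimeric epoxide, or it may be captured transannularly by the C14 carbonyl or the acetate oxygen. The fallback sets out from 26 and comes back at 28. Direct epoxidation of 26 with buffered mCPBA (NaHCO3, CH2Cl2, 0 °C) or dimethyldioxirane places the oxygen on the very face that electrophiles attack and replaces steps 20 and 21; it makes no new compound (F0).

Step 13. Felkin–Anh facial control at C8 or syn simple diastereoselection at C7 may erode in water, or the adduct may lactonize toward O8. The fallback sets out from 18 and 14 and comes back at 19. Bromide 18 is borylated (B2pin2, Pd2(dba)3 cat., DMSO) to methyl (E)-4,4-dimethoxy-2-[(4,4,5,5-tetramethyl-1,3,2-dioxaborolan-2-yl)methyl]but-2-enoate F5. Thermal allylboration of 14 with F5 (toluene, 80 °C) passes through a closed chair transition state that translates the olefin geometry (acetal carbon cis to CH2B) into the 7,8-syn relationship, and triethanolamine work-up gives 19.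

**Further compounds**

F1 | step 16 | methyl ester of the ring-closed seco-lactone as its 6-O-trimethylsilyl ether (C6 epimers; C7–C9 as in 23) | C=C(C)C(=O)O[C@H]1[C@@H](C(=C)C(=O)OC)C(O[Si](C)(C)C)/C=C(C)\CC/C=C2/CO[Si](C(C)(C)C)(C(C)(C)C)O[C@@H]12
F2 | step 16 | methyl (1(10)Z,4Z)-9,14-O-(di-tert-butylsilanediyl)-6-hydroxy-8-(methacryloyloxy)germacra-1(10),4,11(13)-trien-12-oate (C6 epimers) | C=C(C)C(=O)O[C@H]1[C@@H](C(=C)C(=O)OC)C(O)/C=C(C)\CC/C=C2/CO[Si](C(C)(C)C)(C(C)(C)C)O[C@@H]12
F3 | step 16 | methyl (1(10)Z,4Z)-9,14-O-(di-tert-butylsilanediyl)-8-(methacryloyloxy)-6-oxogermacra-1(10),4,11(13)-trien-12-oate | C=C(C)C(=O)O[C@H]1[C@@H](C(=C)C(=O)OC)C(=O)/C=C(C)\CC/C=C2/CO[Si](C(C)(C)C)(C(C)(C)C)O[C@@H]12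
F4 | step 16 | methyl (1(10)Z,4Z,6R,7S,8S,9R)-9,14-O-(di-tert-butylsilanediyl)-6-hydroxy-8-(methacryloyloxy)germacra-1(10),4,11(13)-trien-12-oate | C=C(C)C(=O)O[C@H]1[C@@H](C(=C)C(=O)OC)[C@H](O)/C=C(C)\CC/C=C2/CO[Si](C(C)(C)C)(C(C)(C)C)O[C@@H]12
F0 | step 20 | none | none
F5 | step 13 | methyl (E)-4,4-dimethoxy-2-[(4,4,5,5-tetramethyl-1,3,2-dioxaborolan-2-yl)methyl]but-2-enoate | COC(=O)/C(CB1OC(C)(C)C(C)(C)O1)=C/C(OC)OC
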